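**Retrosynthetic overview** (gibberellane atom numbers, defined in the line below)
1. Target ⇐ silyl-protected precursor; C2–O (Rubottom), C9–H (copper hydride) and C3–OH (bulky hydride) are set last on the rigid pentacycle.
2. Lactone ring: C10 of a Δ9(11)-12-enone is oxidised and captured by the C19 carboxyl, as in the last oxidase step of the pathway.
3. Ring A: C4→C5 then C10→C1, a double Michael addition of a vinyl β-keto ester to the Δ5(10),9(11)-dienone.
4. Ring B: six→five contraction of a 7-ketone, C8 shifting from C7 to C6 and C7 leaving the ring as the carboxyl carbon, as in the biosynthetic kaurenoid→gibberellin step.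
5. Rings C/D: gold Conia-ene on a propargyl Wieland–Miescher-type enone. Order of ring formation: C (with six-membered B) → D → B contraction → A → lactone.

**Assumption and notation (one line):** atom labels C1–C19 are the ent-gibberellane labels of the target (C7 = carboxyl carbon on C6, C19 = lactone carbonyl on C4, C17 = exocyclic CH2, no C20) and are used for every intermediate; β is the face carrying H5, H9 and C15.

The target is the 12-oxo derivative of the 2β,3β-dihydroxy gibberellin 19,10-lactone 7-carboxylic acid. The route has not been run; steps 11 and 12 are proposals, and the facial selectivities at C5 (step 11) and at C9 (step 14) are the weakest points of the plan.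

**Step 1**
Reactants: 1 cyclohexane-1,3-dione; 2 3-bromoprop-1-yne
Product: 3 2-(prop-2-yn-1-yl)cyclohexane-1,3-dione
Conditions: KOH, H2O, rt → 50 °C
Reagents that add atoms: none
Why: C-alkylation (SN2) of the 1,3-dione enolate; no stereocentre is formed.

**Step 2**
Reactants: 3 2-(prop-2-yn-1-yl)cyclohexane-1,3-dione; 4 but-3-en-2-one
Product: 6 (R)-8a-(prop-2-yn-1-yl)-3,4,8,8a-tetrahydronaphthalene-1,6(2H,7H)-dione, via triketone 5 (not isolated)
Conditions: Et3N (1 mol%), neat, rt; then N-tosyl-(Sa)-binam-L-prolinamide (2.5 mol%), PhCO2H (1 mol%), rt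
Reagents that add atoms: none
Why: Robinson annulation (Michael addition, then enamine-mediated Hajos–Parrish-type aldol condensation); the prolinamide selects one of the two enantiotopic ring carbonyls and so fixes C8 in the same spatial sense as (S)-Wieland–Miescher ketone.

**Step 3**
Reactants: 6 (R)-8a-(prop-2-yn-1-yl)-3,4,8,8a-tetrahydronaphthalene-1,6(2H,7H)-dione
Product: 7 C7 ethylene ketal of 6
Conditions: HOCH2CH2OH, TsOH·H2O (cat.), 4 Å molecular sieves, rt
Reagents that add atoms: ethylene glycol, OCCO
Why: chemoselective ketalisation of the saturated ketone (the enone carbonyl is deactivated), routine for Wieland–Miescher ketones; C8 is untouched.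

**Step 4**
Reactants: 7 C7 ethylene ketal of 6
Product: 9 7,7-ethylenedioxy B/C/D enone (12-oxo-Δ9(11); 16-methylene), via silyl dienol ether 8 (not isolated)
Conditions: LiN(SiMe3)2, THF, −78 °C, then t-BuMe2SiCl, DMPU, −78 → 0 °C; then Ph3PAuCl (2 mol%), AgBF4 (2 mol%), toluene–MeOH 10:1, rt
Reagents that add atoms: none
Why: kinetic cross-conjugated enolisation at C13, then gold-catalysed Conia-ene-type 5-exo-dig attack of C13 on the alkyne closes ring D with the exocyclic methylene; the C13 configuration is dictated by the bridge.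

**Step 5**
Reactants: 9 7,7-ethylenedioxy B/C/D enone
Product: 10 B/C/D ene-dione (7,12-dioxo-Δ9(11); 16-methylene)
Conditions: pyridinium p-toluenesulfonate, acetone–H2O, 60 °C
Reagents that add atoms: water, O
Why: acid-catalysed ketal hydrolysis; the enone and the exocyclic alkene survive these mild conditions.

**Step 6**
Reactants: 10 B/C/D ene-dione
Product: 12 6-diazo-7,12-dione, via trifluoroacetyl diketone 11 (not isolated)
Conditions: LiN(SiMe3)2, THF, −78 °C; CF3CO2CH2CF3; then MeSO2N3, Et3N, H2O, MeCN, rt
Reagents that add atoms: methanesulfonyl azide, CS(=O)(=O)N=[N+]=[N-]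
Why: detrifluoroacetylative Regitz diazo transfer; C6 is the only kinetically enolisable α-position (C8 is quaternary, C13 is a bridgehead).

**Step 7**
Reactants: 12 6-diazo-7,12-dione
Product: 13 ring-B-contracted 2-(trimethylsilyl)ethyl 7-oate (12-oxo-Δ9(11); C6 epimers)
Conditions: hν (450 nm LED), Me3SiCH2CH2OH (5 equiv), THF, rt
Reagents that add atoms: 2-(trimethylsilyl)ethanol, C[Si](C)(C)CCO
Why: Wolff rearrangement ring contraction; C8 migrates from C7 to C6 with retention and C7 becomes the exocyclic carboxyl carbon, the same 1,2-shift as the biosynthetic B-ring contraction; C6 is formed as a mixture and fixed in step 11.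

**Step 8**
Reactants: 13 ring-B-contracted 2-(trimethylsilyl)ethyl 7-oate
Product: 14 Δ5(10),9(11)-dien-12-one ester (C6 epimers)
Conditions: DDQ (1.2 equiv), TsOH·H2O (cat.), 1,4-dioxane, 80 °C
Reagents that add atoms: none
Why: acid-mediated quinone dehydrogenation through the extended dienol gives the linear dienone; the cross-conjugated alternative is excluded because C13 is a bridgehead.

**Step 9**
Reactants: 15 tert-butyl propanoate; 16 prop-2-enal
Product: 17 tert-butyl 3-hydroxy-2-methylpent-4-enoate (diastereomers)
Conditions: LiN(i-Pr)2, THF, −78 °C; then 16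
Reagents that add atoms: none
Why: ester-enolate aldol addition (1,2-addition to the enal); both stereocentres are erased or reset later.

**Step 10**
Reactants: 17 tert-butyl 3-hydroxy-2-methylpent-4-enoate
Product: 18 tert-butyl 2-methyl-3-oxopent-4-enoate
Conditions: Dess–Martin periodinane, NaHCO3, CH2Cl2, 0 °C; used at once
Reagents that add atoms: none
Why: Dess–Martin oxidation of the allylic alcohol gives the Nazarov-type vinyl β-keto ester.

**Step 11**
Reactants: 14 Δ5(10),9(11)-dien-12-one ester; 18 tert-butyl 2-methyl-3-oxopent-4-enoate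
Product: 20 tetracyclic silyl enol ether (ring A closed; 3-OTBS-Δ2; C19 tert-butyl ester; Δ9(11)-12-one; C10 epimers), via potassium enolate 19 (not isolated)
Conditions: 18, KN(SiMe3)2, THF, −78 °C; add 14, −78 → −20 °C; then t-BuMe2SiCl, −20 → 0 °C
Reagents that add atoms: tert-butyldimethylsilyl chloride, CC(C)(C)[Si](C)(C)Cl
Why: Proposed new method: the soft β-keto ester enolate adds 1,6 to the dienone at C5 and the resulting extended dienolate closes ring A through its γ-carbon C10 onto the vinyl ketone; the final C3 enolate is silylated in place; the closest known reaction is the base-mediated double Michael annulation of Nazarov reagents with activated cyclohexenones; C4 is expected to add anti to the epimerisable C6 ester (setting C5 and C6 trans) and from the α-face away from the C15–C16 bridge, with the C19 ester axial under reversible Michael conditions; this selectivity is unproven and the C10 epimers do not matter.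

**Step 12**
Reactants: 20 tetracyclic silyl enol ether
Product: 22 19,10-lactone enone (3-OTBS-Δ2; Δ9(11)-12-one), via allylic iodide 21 (not isolated)
Conditions: KN(SiMe3)2, THF, −78 °C; I2 (1.05 equiv); then AgOSO2CF3, 2,6-di-tert-butylpyridine, CH2Cl2, −20 → 0 °C
Reagents that add atoms: none
Why: Proposed new method: γ-deprotonation at C10 gives the extended dienolate, iodination gives the allylic iodide, and silver-assisted SN2′-type displacement by the cis-1,3-disposed tert-butyl ester carbonyl (loss of isobutene) closes the lactone; the closest known reactions are halolactonisation of tert-butyl esters and the α-lactonisation of 5-oxo acids with trivalent iodine; C10–O can only form on the α-face carrying C19, and only the axial-ester C4 epimer can lactonise.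

**Step 13**
Reactants: 22 19,10-lactone enone
Product: 23 2β-(tert-butyldimethylsilyloxy)-3-oxo lactone enone
Conditions: dimethyldioxirane, acetone–CH2Cl2, −78 → 0 °C, then rt
Reagents that add atoms: dimethyldioxirane, CC1(C)OO1
Why: Rubottom oxidation; the electron-rich silyl enol ether is epoxidised faster than the 16-ene or the enone, from the exo (β) face of the lactone-bridged ring A, and the silyloxy epoxide opens with 1,4-silyl migration on warming to give the 2β-silyloxy ketone.

**Step 14**
Reactants: 23 2β-(tert-butyldimethylsilyloxy)-3-oxo lactone enone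
Product: 24 9βH 12-silyl enol ether (Δ11; 3-ketone retained)
Conditions: [(Ph3P)CuH]6 (0.4 equiv), t-BuMe2SiCl, benzene–THF, rt
Reagents that add atoms: tert-butyldimethylsilyl chloride, CC(C)(C)[Si](C)(C)Cl
Why: copper hydride conjugate reduction with silyl trapping; hydride is expected at C9 from the β-face, anti to the axial C10–O bond that shields the α-face (the bias an axial C10 substituent exerts in 9(11)-kaurenes), placing H9 syn to C15 and masking C12 as its enol ether, while the isolated ketone and the 16-ene are not reduced; this face selectivity is unproven.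

**Step 15**
Reactants: 24 9βH 12-silyl enol ether
Product: 25 3β-alcohol (2β-OTBS; 12-OTBS enol ether; 2-(trimethylsilyl)ethyl ester)
Conditions: K[HB(s-Bu)3], THF, −78 °C; aq. NH4Cl
Reagents that add atoms: none
Why: bulky-hydride reduction of the only free ketone by equatorial attack gives the axial 3β-alcohol, cis to the 2β-oxygen; the selectivity rests on analogy with 3-oxo gibberellin reductions.

**Step 16**
Reactants: 25 3β-alcohol
Product: 26 2β,3β-dihydroxy-12-oxo-16-methylene 19,10-lactone 7-carboxylic acid (target)
Conditions: Bu4NF, AcOH, THF, 0 °C → rt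
Reagents that add atoms: none
Why: fluoride-mediated global desilylation removes the 2-O-silyl ether, unmasks the 12-ketone from its enol ether and cleaves the 2-(trimethylsilyl)ethyl ester by β-elimination, without touching any stereocentre; the acetic acid buffer guards the 3-hydroxy lactone against retro-aldol epimerisation.

**Compound list**
1 | cyclohexane-1,3-dione | O=C1CCCC(=O)C1 | starting material
2 | 3-bromoprop-1-yne | C#CCBr | starting material
3 | 2-(prop-2-yn-1-yl)cyclohexane-1,3-dione | C#CCC1C(=O)CCCC1=O | intermediate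
4 | but-3-en-2-one | CC(=O)C=C | starting material
5 | 2-(3-oxobutyl)-2-(prop-2-yn-1-yl)cyclohexane-1,3-dione | CC(=O)CCC1(CC#C)C(=O)CCCC1=O | intermediate
6 | (R)-8a-(prop-2-yn-1-yl)-3,4,8,8a-tetrahydronaphthalene-1,6(2H,7H)-dione | C#CC[C@]12CCC(=O)C=C1CCCC2=O | intermediate
7 | C7 ethylene ketal of 6 | C#CC[C@]12CCC(=O)C=C1CCCC21OCCO1 | intermediate
8 | 12-(tert-butyldimethylsilyloxy)-9(11),12-diene of 7 | C#CC[C@]12CC=C(O[Si](C)(C)C(C)(C)C)C=C1CCCC21OCCO1 | intermediate
9 | 7,7-ethylenedioxy B/C/D enone (12-oxo-Δ9(11); 16-methylene; C15 β) | C=C1C[C@]23C[C@H]1C(=O)C=C2CCCC31OCCO1 | intermediate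
10 | B/C/D ene-dione (7,12-dioxo-Δ9(11); 16-methylene) | C=C1C[C@]23C[C@H]1C(=O)C=C2CCCC3=O | intermediate
11 | 6-trifluoroacetyl derivative of 10 | C=C1C[C@]23C[C@H]1C(=O)C=C2CCC(C(=O)C(F)(F)F)C3=O | intermediate
12 | 6-diazo-7,12-dione | C=C1C[C@]23C[C@H]1C(=O)C=C2CCC(=[N+]=[N-])C3=O | intermediate
13 | ring-B-contracted 2-(trimethylsilyl)ethyl 7-oate (C6 epimers) | C=C1C[C@]23C[C@H]1C(=O)C=C2CCC3C(=O)OCC[Si](C)(C)C | intermediate
14 | Δ5(10),9(11)-dien-12-one ester (C6 epimers) | C=C1C[C@]23C[C@H]1C(=O)C=C2C=CC3C(=O)OCC[Si](C)(C)C | intermediate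
15 | tert-butyl propanoate | CCC(=O)OC(C)(C)C | starting material
16 | prop-2-enal | C=CC=O | starting material
17 | tert-butyl 3-hydroxy-2-methylpent-4-enoate | C=CC(O)C(C)C(=O)OC(C)(C)C | intermediate
18 | tert-butyl 2-methyl-3-oxopent-4-enoate | C=CC(=O)C(C)C(=O)OC(C)(C)C | intermediate
19 | potassium C3 enolate of the annulated tetracycle (C10 epimers) | C=C1C[C@]23C[C@H]1C(=O)C=C2C4CC=C([O-])[C@@](C)(C(=O)OC(C)(C)C)[C@H]4[C@@H]3C(=O)OCC[Si](C)(C)C.[K+] | intermediate
20 | tetracyclic silyl enol ether (C10 epimers) | C=C1C[C@]23C[C@H]1C(=O)C=C2C4CC=C(O[Si](C)(C)C(C)(C)C)[C@@](C)(C(=O)OC(C)(C)C)[C@H]4[C@@H]3C(=O)OCC[Si](C)(C)C | intermediate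
21 | 11-iodo-Δ9(10)-12-ketone (C11 epimers) | C=C1C[C@]23C[C@H]1C(=O)C(I)C2=C4CC=C(O[Si](C)(C)C(C)(C)C)[C@@](C)(C(=O)OC(C)(C)C)[C@H]4[C@@H]3C(=O)OCC[Si](C)(C)C | intermediate
22 | 19,10-lactone enone (3-OTBS-Δ2) | C=C1C[C@]23C[C@H]1C(=O)C=C2[C@@]12CC=C(O[Si](C)(C)C(C)(C)C)[C@@](C)(C(=O)O1)[C@H]2[C@@H]3C(=O)OCC[Si](C)(C)C | intermediate
23 | 2β-(tert-butyldimethylsilyloxy)-3-oxo lactone enone | C=C1C[C@]23C[C@H]1C(=O)C=C2[C@@]12C[C@H](O[Si](C)(C)C(C)(C)C)C(=O)[C@@](C)(C(=O)O1)[C@H]2[C@@H]3C(=O)OCC[Si](C)(C)C | intermediate
24 | 9βH 12-silyl enol ether | C=C1C[C@]23C[C@H]1C(O[Si](C)(C)C(C)(C)C)=C[C@H]2[C@@]12C[C@H](O[Si](C)(C)C(C)(C)C)C(=O)[C@@](C)(C(=O)O1)[C@H]2[C@@H]3C(=O)OCC[Si](C)(C)C | intermediate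
25 | 3β-alcohol | C=C1C[C@]23C[C@H]1C(O[Si](C)(C)C(C)(C)C)=C[C@H]2[C@@]12C[C@H](O[Si](C)(C)C(C)(C)C)[C@H](O)[C@@](C)(C(=O)O1)[C@H]2[C@@H]3C(=O)OCC[Si](C)(C)C | intermediate
26 | 2β,3β-dihydroxy-12-oxo-16-methylene 19,10-lactone 7-carboxylic acid | C=C1C[C@]23C[C@H]1C(=O)C[C@H]2[C@@]12C[C@H](O)[C@H](O)[C@@](C)(C(=O)O1)[C@H]2[C@@H]3C(=O)O | target

**Totals:** 16 steps; longest linear sequence 14 steps (steps 1–8 and 11–16; steps 9–10 are a two-step branch).

**Three steps most likely to fail, each with a fallback**

Step 11 (one-pot 1,6/γ double Michael): face selectivity at C5 relative to C8, the C4 ester/methyl orientation, competing deprotonation of 14 at C6 and polymerisation of 18 are all open. The fallback sets out from 13 and comes back at 20, building the ring A chain first and closing the ring intramolecularly. Treat 13 with t-BuMe2SiOSO2CF3/Et3N to give the extended silyl dienol ether F1. A Mukaiyama–Michael reaction of F1 with 18 (TiCl4, CH2Cl2, −78 °C) at the γ-carbon gives the C10-alkylated enone F2. DDQ/TsOH then gives the side-chain dienone F3. An equilibrating intramolecular 1,6-Michael addition (Cs2CO3, MeCN) followed by KN(SiMe3)2/t-BuMe2SiCl returns 20.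

Step 12 (iodination and silver-assisted lactonisation): iodination may go to C6 or the enol ether, or the allylic iodide may eliminate. The fallback sets out from 20 and comes back at 22, making the C10–O bond first and closing the lactone afterwards. γ-Oxygenate the potassium dienolate of 20 with O2 in the presence of P(OEt)3 (KN(SiMe3)2, THF, −78 °C) to the 10α-hydroxy enone F4. ZnBr2 in CH2Cl2 then cleaves the tert-butyl ester with loss of isobutene, and the γ-hydroxy acid closes to the γ-lactone 22. The oxygenation face is not directed, so only the 10α-epimer of F4 goes forward.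

Step 14 (conjugate reduction at C9): the β-carbon is flanked by two quaternary centres, and hydride attack from the α-face, which is the axial direction with respect to ring C, would give the 9-epimer. The fallback sets out from 23 and comes back at 24, replacing substrate control by catalyst control and the metal hydride by an organic hydride donor. Iminium-catalysed transfer hydrogenation of 23 reduces only the enone and gives the saturated 9βH 3,12-diketone F5. The catalyst is the L-valine tert-butyl ester salt of 3,3′-bis(2,4,6-triisopropylphenyl)-binol hydrogen phosphate, with both enantiomers of the phosphate screened for the one that delivers hydride to the β-face; the hydride donor is diethyl 2,6-dimethyl-1,4-dihydropyridine-3,5-dicarboxylate in Bu2O at 60 °C. The more accessible C12 ketone, which can enolise only toward C11, is then silylated (t-BuMe2SiOSO2CF3, Et3N, CH2Cl2, −78 °C) to return 24.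

**Further compounds**
F1 | step 11 | extended 12-(tert-butyldimethylsilyloxy)-9(10),11-diene of 13 | C=C1C[C@]23C[C@H]1C(O[Si](C)(C)C(C)(C)C)=CC2=CCC3C(=O)OCC[Si](C)(C)C
F2 | step 11 | C10-alkylated enone carrying the β-keto ester side chain | C=C1C[C@]23C[C@H]1C(=O)C=C2C(CCC(=O)C(C)C(=O)OC(C)(C)C)CC3C(=O)OCC[Si](C)(C)C
F3 | step 11 | Δ5(10),9(11)-dienone carrying the C10 side chain | C=C1C[C@]23C[C@H]1C(=O)C=C2C(CCC(=O)C(C)C(=O)OC(C)(C)C)=CC3C(=O)OCC[Si](C)(C)C
F4 | step 12 | 10α-hydroxy enone (C19 tert-butyl ester) | C=C1C[C@]23C[C@H]1C(=O)C=C2[C@]4(O)CC=C(O[Si](C)(C)C(C)(C)C)[C@@](C)(C(=O)OC(C)(C)C)[C@H]4[C@@H]3C(=O)OCC[Si](C)(C)C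
F5 | step 14 | saturated 9βH 2β-(tert-butyldimethylsilyloxy)-3,12-dioxo lactone | C=C1C[C@]23C[C@H]1C(=O)C[C@H]2[C@@]12C[C@H](O[Si](C)(C)C(C)(C)C)C(=O)[C@@](C)(C(=O)O1)[C@H]2[C@@H]3C(=O)OCC[Si](C)(C)C
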